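## Retrosynthetic overview

1. Target 10 ⇐ hexa-protected ester 9 by one global Lewis-acid dealkylation (3 OMe, 2 OBn, 1 CO2Bn).
2. 9 ⇐ ester C–O bond between cinnamic acid 5 and (R)-alcohol 7; the stereocentre is bought with danshensu 6.
3. 5 ⇐ key C3(coumarin)–O–aryl bond between 3-bromoscoparone 3 and ferulic acid 4, by a new Cu-catalysed vinylic C–O coupling.
4. 3 ⇐ scoparone 1 (C3 bromination); 7 ⇐ sodium danshensu 6 (tribenzylation).
5. No ring is built: the coumarin and both benzene rings come intact from 1, 4 and 6, and no C–C bond is formed anywhere in the route.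

Assumption: scoparone, (E)-ferulic acid and sodium (R)-danshensu are taken as inexpensive catalogue materials; the (R) stereocentre is taken from the last of these.

## Route

Step 1
Reactants: 1 scoparone (6,7-dimethoxy-2H-chromen-2-one)
Product: 3 3-bromo-6,7-dimethoxy-2H-chromen-2-one, via trans-3,4-dibromo-6,7-dimethoxychroman-2-one 2 (not isolated)
Conditions: Br2 (1.05 equiv), CH2Cl2, 0 °C → rt; then Et3N (2.5 equiv), 0 °C → rt
Reagents that add atoms: bromine, BrBr
Why: Electrophilic addition of Br2 across the enol-ether-like C3=C4 bond, then base-induced dehydrobromination (loss of the acidic C3–H and the benzylic C4–Br), is the classical addition–elimination route to 3-bromocoumarins.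

Step 2
Reactants: 3 3-bromo-6,7-dimethoxy-2H-chromen-2-one; 4 (E)-ferulic acid
Product: 5 (2E)-3-{4-[(6,7-dimethoxy-2-oxo-2H-chromen-3-yl)oxy]-3-methoxyphenyl}prop-2-enoic acid
Conditions: 3 (1.2 equiv), CuI (10 mol %), picolinic acid (20 mol %), K3PO4 (3 equiv), 4 Å MS, degassed DMSO, 80 °C, Ar; then 1 M HCl to pH 2
Reagents that add atoms: none
Why: Proposed new method: Cu(I)/picolinate-catalysed Ullmann-type C(sp2)–O coupling at C3 of a 3-bromocoumarin with an unprotected hydroxycinnamic acid used as its dianion; the phenoxide of 4 binds Cu(I), the cuprate adds oxidatively into the weak, enoate-activated C3–Br bond, and C–O reductive elimination gives the ipso (C3) aryl enol ether instead of the cine (C4) product of uncatalysed addition–elimination, with the carboxylate as a spectator; the closest known reaction type is Cu-catalysed O-arylation and O-vinylation of phenols with aryl and simple vinyl halides, together with Pd- or Cu-catalysed C–N coupling of 3-bromocoumarins.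

Step 3
Reactants: 6 sodium (2R)-3-(3,4-dihydroxyphenyl)-2-hydroxypropanoate (sodium danshensu)
Product: 7 benzyl (2R)-3-[3,4-bis(benzyloxy)phenyl]-2-hydroxypropanoate
Conditions: BnBr (3.3 equiv), K2CO3 (2.2 equiv), DMF, rt, 16 h
Reagents that add atoms: benzyl bromide, BrCc1ccccc1
Why: Williamson alkylation under carbonate benzylates the carboxylate and both phenols but not the un-ionised secondary alcohol, and the chiral-pool (R) centre is not touched.

Step 4
Reactants: 5 (2E)-3-{4-[(6,7-dimethoxy-2-oxo-2H-chromen-3-yl)oxy]-3-methoxyphenyl}prop-2-enoic acid; 7 benzyl (2R)-3-[3,4-bis(benzyloxy)phenyl]-2-hydroxypropanoate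
Product: 9 benzyl (2R)-3-[3,4-bis(benzyloxy)phenyl]-2-{[(2E)-3-{4-[(6,7-dimethoxy-2-oxo-2H-chromen-3-yl)oxy]-3-methoxyphenyl}prop-2-enoyl]oxy}propanoate, via acyl chloride 8 (not isolated)
Conditions: (COCl)2 (1.3 equiv), DMF (cat.), CH2Cl2, 0 °C → rt, evaporate; then 7 (1.1 equiv), pyridine (3 equiv), DMAP (10 mol %), CH2Cl2, 0 °C → rt
Reagents that add atoms: oxalyl chloride, ClC(=O)C(=O)Cl (its chlorine is carried only by intermediate 8; no atom of it remains in 9)
Why: Vilsmeier-type acid chloride formation followed by DMAP-catalysed O-acylation of the α-hydroxy ester forms the ester at oxygen only, so the (R) centre is retained and the non-enolisable cinnamoyl chloride keeps its E geometry.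

Step 5
Reactants: 9 benzyl (2R)-3-[3,4-bis(benzyloxy)phenyl]-2-{[(2E)-3-{4-[(6,7-dimethoxy-2-oxo-2H-chromen-3-yl)oxy]-3-methoxyphenyl}prop-2-enoyl]oxy}propanoate
Product: 10 (2R)-3-(3,4-dihydroxyphenyl)-2-{[(2E)-3-{4-[(6,7-dihydroxy-2-oxo-2H-chromen-3-yl)oxy]-3-hydroxyphenyl}prop-2-enoyl]oxy}propanoic acid
Conditions: BBr3 (12 equiv), pentamethylbenzene (6 equiv), CH2Cl2, −78 → 0 °C, dark; ice-water quench; degassed RP-HPLC (MeCN/H2O, 0.1 % HCO2H)
Reagents that add atoms: none
Why: BBr3 ether and ester dealkylation cleaves only O–CH3 and O–CH2Ph bonds (benzyl cations trapped by pentamethylbenzene), whereas the aryl–O–vinyl ether, the lactone and the secondary cinnamate have no SN-labile alkyl carbon, and the non-basic conditions leave the stereocentre and the E-alkene intact.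

## Compound list

1 | scoparone (6,7-dimethoxy-2H-chromen-2-one) | COc1cc2ccc(=O)oc2cc1OC | starting material
2 | (±)-trans-3,4-dibromo-6,7-dimethoxy-3,4-dihydro-2H-chromen-2-one (racemic, one enantiomer drawn) | Br[C@H]1[C@H](Br)c2cc(OC)c(OC)cc2OC1=O | intermediate (not isolated)
3 | 3-bromo-6,7-dimethoxy-2H-chromen-2-one | COc1cc2cc(Br)c(=O)oc2cc1OC | intermediate
4 | (E)-ferulic acid, (2E)-3-(4-hydroxy-3-methoxyphenyl)prop-2-enoic acid | COc1cc(/C=C/C(=O)O)ccc1O | starting material
5 | (2E)-3-{4-[(6,7-dimethoxy-2-oxo-2H-chromen-3-yl)oxy]-3-methoxyphenyl}prop-2-enoic acid | OC(=O)/C=C/c1ccc(Oc2cc3cc(OC)c(OC)cc3oc2=O)c(OC)c1 | intermediate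
6 | sodium (2R)-3-(3,4-dihydroxyphenyl)-2-hydroxypropanoate (sodium danshensu) | [Na+].[O-]C(=O)[C@H](O)Cc1ccc(O)c(O)c1 | starting material
7 | benzyl (2R)-3-[3,4-bis(benzyloxy)phenyl]-2-hydroxypropanoate | O[C@H](Cc1ccc(OCc2ccccc2)c(OCc2ccccc2)c1)C(=O)OCc1ccccc1 | intermediate
8 | (2E)-3-{4-[(6,7-dimethoxy-2-oxo-2H-chromen-3-yl)oxy]-3-methoxyphenyl}prop-2-enoyl chloride | ClC(=O)/C=C/c1ccc(Oc2cc3cc(OC)c(OC)cc3oc2=O)c(OC)c1 | intermediate (not isolated)
9 | benzyl (2R)-3-[3,4-bis(benzyloxy)phenyl]-2-{[(2E)-3-{4-[(6,7-dimethoxy-2-oxo-2H-chromen-3-yl)oxy]-3-methoxyphenyl}prop-2-enoyl]oxy}propanoate | O=C(/C=C/c1ccc(Oc2cc3cc(OC)c(OC)cc3oc2=O)c(OC)c1)O[C@H](Cc1ccc(OCc2ccccc2)c(OCc2ccccc2)c1)C(=O)OCc1ccccc1 | intermediate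
10 | (2R)-3-(3,4-dihydroxyphenyl)-2-{[(2E)-3-{4-[(6,7-dihydroxy-2-oxo-2H-chromen-3-yl)oxy]-3-hydroxyphenyl}prop-2-enoyl]oxy}propanoic acid | O=C(/C=C/c1ccc(Oc2cc3cc(O)c(O)cc3oc2=O)c(O)c1)O[C@H](Cc1ccc(O)c(O)c1)C(=O)O | target

## Step count and risks

Total step count: 5. Longest linear sequence: 4 (steps 1, 2, 4, 5: 1 → 3 → 5 → 9 → 10); step 3 is a one-step side branch.

The three steps most likely to fail:

**Step 2 (the proposed new C–O coupling).** The risks are cine substitution to the 4-aryloxy isomer, base-induced lactone opening with Perkin ring contraction of 3 to a benzofuran-2-carboxylate, and hydrodebromination back to 1. The product is identified by its H-4 singlet near 7.2 ppm; a 4-aryloxy isomer would instead show an H-3 singlet near 5.5 ppm. The fallback uses known chemistry, sets out from 4 and comes back at 5. Ferulic acid 4 is O-alkylated with chloroacetic acid (aq. NaOH, reflux; then HCl) to (2E)-3-[4-(carboxymethoxy)-3-methoxyphenyl]prop-2-enoic acid F1. F1 is then condensed with commercial 2-hydroxy-4,5-dimethoxybenzaldehyde (2 equiv) under Perkin–Oglialoro conditions (Ac2O, Et3N, 120 °C; aqueous NaHCO3, then acid). Only the aryloxyacetyl CH2 is enolisable, so the coumarin ring closes on that carboxyl, while the cinnamic carboxyl is carried as a mixed anhydride and hydrolysed on work-up, giving 5.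

**Step 4 (acylation of the hindered, weakly nucleophilic α-hydroxy ester).** The risks are sluggish acylation and damage to the electron-rich aryl enol ether during acid chloride formation. The fallback replaces acylation by alkylative esterification with double inversion; it sets out from 7 and 5 and comes back at 9. Alcohol 7 is converted under Appel conditions (PPh3, CBr4, CH2Cl2, 0 °C; inversion) into benzyl (2S)-3-[3,4-bis(benzyloxy)phenyl]-2-bromopropanoate F2. The caesium salt of 5 (Cs2CO3 0.5 equiv, DMF, rt) then displaces bromide in an SN2 reaction with a second inversion, giving (R)-configured 9. The ee must be checked by chiral HPLC because bromide exchange can erode it.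

**Step 5 (global BBr3 deprotection of six groups on an oxidation-prone polyphenol ester).** The risks are incomplete demethylation, cleavage of the cinnamate ester and C-benzylation. The fallback moves the demethylation ahead of ester formation; it sets out from 5 and comes back at 10. Acid 5 is demethylated with BBr3 (CH2Cl2, −78 °C → rt) to (2E)-3-{4-[(6,7-dihydroxy-2-oxo-2H-chromen-3-yl)oxy]-3-hydroxyphenyl}prop-2-enoic acid F3. Its carboxylate alone (KHCO3 1.05 equiv, DMF, rt) is alkylated with the (S)-bromide F2, made from 7 as described for step 4. This gives benzyl (2R)-3-[3,4-bis(benzyloxy)phenyl]-2-{[(2E)-3-{4-[(6,7-dihydroxy-2-oxo-2H-chromen-3-yl)oxy]-3-hydroxyphenyl}prop-2-enoyl]oxy}propanoate F4. The three benzyl groups of F4 are then removed with BCl3/pentamethylbenzene (CH2Cl2, −78 °C), which spares esters and alkenes, to give 10.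

Further compounds
F1 | step 2 | (2E)-3-[4-(carboxymethoxy)-3-methoxyphenyl]prop-2-enoic acid | OC(=O)COc1ccc(/C=C/C(=O)O)cc1OC
F2 | step 4 | benzyl (2S)-3-[3,4-bis(benzyloxy)phenyl]-2-bromopropanoate | Br[C@@H](Cc1ccc(OCc2ccccc2)c(OCc2ccccc2)c1)C(=O)OCc1ccccc1
F3 | step 5 | (2E)-3-{4-[(6,7-dihydroxy-2-oxo-2H-chromen-3-yl)oxy]-3-hydroxyphenyl}prop-2-enoic acid | OC(=O)/C=C/c1ccc(Oc2cc3cc(O)c(O)cc3oc2=O)c(O)c1
F4 | step 5 | benzyl (2R)-3-[3,4-bis(benzyloxy)phenyl]-2-{[(2E)-3-{4-[(6,7-dihydroxy-2-oxo-2H-chromen-3-yl)oxy]-3-hydroxyphenyl}prop-2-enoyl]oxy}propanoate | O=C(/C=C/c1ccc(Oc2cc3cc(O)c(O)cc3oc2=O)c(O)c1)O[C@H](Cc1ccc(OCc2ccccc2)c(OCc2ccccc2)c1)C(=O)OCc1ccccc1
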